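**Strategy.** Ring A is constructed, not substituted. Its C1 (the CH2OH carbon) and C2 (the bridge carbon) are tied through oxygen as a 1-aryl-1,3-dihydroisobenzofuran, so a cobalt-mediated (2+2+2) cycloaddition closes the benzene ring and the fused furan ring together: an ether-tethered diyne supplies C6, C1, C2 and C3, a diborylethyne supplies C4 and C5. One operation forms C1–C2, C3–C4 and C5–C6 and programs every position: silicon at C3 (later bromine), boron at C4 and C5 (later hydroxyl), hydrogen at C6. The precursor is the propargyl ether of a trimethylsilyl-capped propargylic alcohol carrying the finished, methyl-protected ring B.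

Key step: step 5

**Remarks on the chemistry**
- Ring A numbering: C1 bears CH2OH, C2 the bridge CH2, C3 Br, C4 and C5 OH, C6 H. Ring B is the 2,3-dibromo-4,5-dihydroxyphenyl ring.
- The target is achiral. The single stereocentre of the intermediates (the carbinol/acetal carbon) is carried as the racemate and disappears when it becomes the CH2 bridge.
- The cyclic ether is reduced while ring A still carries boron. After oxidation the freed CH2OH would sit para to a phenol and could itself be reduced.
- BBr3 is expected to turn the electron-rich benzylic alcohol into its bromide, so an aqueous solvolysis is built into the last step.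

**Route**

Step 1
Reactants: 1 5-bromovanillin (3-bromo-4-hydroxy-5-methoxybenzaldehyde)
Product: 2 2,3-dibromo-4-hydroxy-5-methoxybenzaldehyde
Conditions: Br2 (1.2 equiv), Fe powder (cat.), AcOH, rt → 50 °C
Reagents that add atoms: bromine, BrBr
Why: Electrophilic aromatic bromination (iron-catalysed halogenation); of the two free positions only C2 is para to the methoxy donor, so the second bromine should enter there and give the 2,3-dibromo pattern of ring B.

Step 2
Reactants: 2 2,3-dibromo-4-hydroxy-5-methoxybenzaldehyde
Product: 3 2,3-dibromo-4,5-dimethoxybenzaldehyde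
Conditions: MeI, K2CO3, DMF, rt
Reagents that add atoms: iodomethane, CI
Why: Williamson O-methylation of the acidic phenol in a dipolar aprotic solvent; the aldehyde and the aryl bromides are inert to these conditions.

Step 3
Reactants: 3 2,3-dibromo-4,5-dimethoxybenzaldehyde; 4 ethynyltrimethylsilane
Product: 5 racemic 1-(2,3-dibromo-4,5-dimethoxyphenyl)-3-(trimethylsilyl)prop-2-yn-1-ol
Conditions: 4 (1.3 equiv), n-BuLi (1.2 equiv), THF, −78 °C; then 3, −78 → −20 °C; aq. NH4Cl
Reagents that add atoms: none
Why: 1,2-Addition of a lithium acetylide to a non-enolisable aryl aldehyde; the excess of alkyne over n-BuLi leaves no alkyllithium that could exchange with the aryl bromides, and the new carbinol stereocentre forms as the racemate, which suffices because this carbon ends as the CH2 bridge.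

Step 4
Reactants: 5 racemic 1-(2,3-dibromo-4,5-dimethoxyphenyl)-3-(trimethylsilyl)prop-2-yn-1-ol; 6 propargyl bromide
Product: 7 racemic [3-(2,3-dibromo-4,5-dimethoxyphenyl)-3-(prop-2-yn-1-yloxy)prop-1-yn-1-yl]trimethylsilane
Conditions: NaH, THF, 0 °C; then 6, Bu4NI (cat.), 0 °C → rt
Reagents that add atoms: none
Why: Williamson etherification of the sodium alkoxide with a reactive propargylic bromide in aprotic THF, where the alkynyl C–Si bond (labile mainly to hydroxide or alkoxide in protic media) and the aryl bromides should survive.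

Step 5
Reactants: 7 racemic [3-(2,3-dibromo-4,5-dimethoxyphenyl)-3-(prop-2-yn-1-yloxy)prop-1-yn-1-yl]trimethylsilane; 8 1,2-bis(4,4,5,5-tetramethyl-1,3,2-dioxaborolan-2-yl)ethyne
Product: 9 racemic 1-(2,3-dibromo-4,5-dimethoxyphenyl)-5,6-bis(4,4,5,5-tetramethyl-1,3,2-dioxaborolan-2-yl)-7-(trimethylsilyl)-1,3-dihydroisobenzofuran
Conditions: CpCo(CO)2 (30 mol %), 8 (3 equiv), degassed o-xylene, reflux, hν (visible lamp), 7 added by syringe pump
Reagents that add atoms: none
Why: Light and heat strip CO from CpCo(CO)2, and the CpCo fragment (monovalent cobalt) couples the two tethered alkynes of 7 oxidatively to a bicyclic cobaltacyclopentadiene (trivalent cobalt), which makes C1–C2; alkyne 8 then inserts and reductive elimination makes C3–C4 and C5–C6 and releases the arene. The closest known reaction type is the cobalt-mediated (2+2+2) cocyclisation of 1,6-diynes with alkynylboronates and with bis(trimethylsilyl)ethyne. The benzene ring closes by the union of three alkynes, and the dihydrofuran ring closes in the oxidative-coupling event, because the two carbons joined there are already linked by the three-atom C–O–C tether (five-membered ring). No stereocentre is created, and the racemic carbinol carbon is a spectator. The step needs cross-cyclisation in preference to self-trimerisation and a single regiochemistry: the tether makes 7 the metallacycle partner, slow addition keeps it dilute, the bulky symmetrical alkyne 8 should not trimerise readily and offers no regiochemical choice, and the alkyne termini fix silicon at C3, boron at C4 and C5 and hydrogen at C6.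

Step 6
Reactants: 9 racemic 1-(2,3-dibromo-4,5-dimethoxyphenyl)-5,6-bis(4,4,5,5-tetramethyl-1,3,2-dioxaborolan-2-yl)-7-(trimethylsilyl)-1,3-dihydroisobenzofuran
Product: 10 racemic 7-bromo-1-(2,3-dibromo-4,5-dimethoxyphenyl)-5,6-bis(4,4,5,5-tetramethyl-1,3,2-dioxaborolan-2-yl)-1,3-dihydroisobenzofuran
Conditions: Br2 (1.05 equiv), CH2Cl2, −78 → 0 °C; aq. Na2S2O3/NaHCO3
Reagents that add atoms: bromine, BrBr
Why: Electrophilic ipso-substitution (bromodesilylation): attack at the silicon-bearing carbon gives a β-silyl-stabilised arenium ion that loses the silyl group, so bromine enters only at C3; strain relief at this crowded carbon helps, the C–B bonds of pinacol boronates are not activated toward Br2 without a Lewis base, and the one free position of ring B (ortho to a methoxy group, para to bromine) is unreactive.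

Step 7
Reactants: 10 racemic 7-bromo-1-(2,3-dibromo-4,5-dimethoxyphenyl)-5,6-bis(4,4,5,5-tetramethyl-1,3,2-dioxaborolan-2-yl)-1,3-dihydroisobenzofuran
Product: 11 [3-bromo-2-(2,3-dibromo-4,5-dimethoxybenzyl)-4,5-bis(4,4,5,5-tetramethyl-1,3,2-dioxaborolan-2-yl)phenyl]methanol
Conditions: Et3SiH (3 equiv), CF3CO2H/CH2Cl2 (1:1), 0 °C → rt; aq. NaHCO3
Reagents that add atoms: none
Why: Ionic hydrogenation: the protonated cyclic ether ionises at the doubly benzylic carbon (cation carried by both aryl rings, with the para-methoxy group of ring B as donor) and Et3SiH delivers hydride, whereas the primary benzylic C–O bond on the boron-bearing, electron-poor ring A should not ionise, so the CH2 bridge forms and the CH2OH is released intact.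

Step 8
Reactants: 11 [3-bromo-2-(2,3-dibromo-4,5-dimethoxybenzyl)-4,5-bis(4,4,5,5-tetramethyl-1,3,2-dioxaborolan-2-yl)phenyl]methanol
Product: 12 3-bromo-4-(2,3-dibromo-4,5-dimethoxybenzyl)-5-(hydroxymethyl)benzene-1,2-diol
Conditions: 30% H2O2, aq. NaOH, THF, 0 °C, argon; then aq. Na2S2O3, 1 M HCl
Reagents that add atoms: hydrogen peroxide, OO
Why: Oxidation of aryl C–B bonds by hydroperoxide (boronate formation, then 1,2-migration of the aryl carbon from boron to oxygen), which places hydroxyl exactly where boron stood at C4 and C5; the catechol stays masked as its borate until the acidic work-up, and any silyl or trifluoroacetyl residue on the CH2OH is cleaved by the base.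

Step 9
Reactants: 12 3-bromo-4-(2,3-dibromo-4,5-dimethoxybenzyl)-5-(hydroxymethyl)benzene-1,2-diol
Product: 14 3,4-dibromo-5-[2-bromo-3,4-dihydroxy-6-(hydroxymethyl)benzyl]benzene-1,2-diol (CNP0203154.0), via benzylic bromide 13 (not isolated)
Conditions: BBr3 (6 equiv), CH2Cl2, −78 °C → rt; H2O, 0 °C; then acetone/H2O (1:1), rt
Reagents that add atoms: water, O (oxygen of the re-formed CH2OH); boron tribromide, BrB(Br)Br (benzylic bromine of intermediate 13 only)
Why: Lewis-acid cleavage of the two aryl methyl ethers by BBr3, which should also convert the electron-rich benzylic alcohol into bromide 13; this para-hydroxybenzylic bromide is expected to solvolyse readily in aqueous acetone (through a quinone-methide-like cation) and return the alcohol.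

**Compound list**

1 | 5-bromovanillin (3-bromo-4-hydroxy-5-methoxybenzaldehyde) | O=Cc1cc(Br)c(O)c(OC)c1 | starting material
2 | 2,3-dibromo-4-hydroxy-5-methoxybenzaldehyde | O=Cc1cc(OC)c(O)c(Br)c1Br | intermediate
3 | 2,3-dibromo-4,5-dimethoxybenzaldehyde | O=Cc1cc(OC)c(OC)c(Br)c1Br | intermediate
4 | ethynyltrimethylsilane | C#C[Si](C)(C)C | starting material
5 | racemic 1-(2,3-dibromo-4,5-dimethoxyphenyl)-3-(trimethylsilyl)prop-2-yn-1-ol | OC(C#C[Si](C)(C)C)c1cc(OC)c(OC)c(Br)c1Br | intermediate
6 | propargyl bromide | C#CCBr | starting material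
7 | racemic [3-(2,3-dibromo-4,5-dimethoxyphenyl)-3-(prop-2-yn-1-yloxy)prop-1-yn-1-yl]trimethylsilane | C#CCOC(C#C[Si](C)(C)C)c1cc(OC)c(OC)c(Br)c1Br | intermediate
8 | 1,2-bis(4,4,5,5-tetramethyl-1,3,2-dioxaborolan-2-yl)ethyne | CC1(C)OB(C#CB2OC(C)(C)C(C)(C)O2)OC1(C)C | starting material
9 | racemic 1-(2,3-dibromo-4,5-dimethoxyphenyl)-5,6-bis(4,4,5,5-tetramethyl-1,3,2-dioxaborolan-2-yl)-7-(trimethylsilyl)-1,3-dihydroisobenzofuran | C[Si](C)(C)c1c(B2OC(C)(C)C(C)(C)O2)c(B2OC(C)(C)C(C)(C)O2)cc2c1C(c1cc(OC)c(OC)c(Br)c1Br)OC2 | intermediate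
10 | racemic 7-bromo-1-(2,3-dibromo-4,5-dimethoxyphenyl)-5,6-bis(4,4,5,5-tetramethyl-1,3,2-dioxaborolan-2-yl)-1,3-dihydroisobenzofuran | Brc1c(B2OC(C)(C)C(C)(C)O2)c(B2OC(C)(C)C(C)(C)O2)cc2c1C(c1cc(OC)c(OC)c(Br)c1Br)OC2 | intermediate
11 | [3-bromo-2-(2,3-dibromo-4,5-dimethoxybenzyl)-4,5-bis(4,4,5,5-tetramethyl-1,3,2-dioxaborolan-2-yl)phenyl]methanol | OCc1cc(B2OC(C)(C)C(C)(C)O2)c(B2OC(C)(C)C(C)(C)O2)c(Br)c1Cc1cc(OC)c(OC)c(Br)c1Br | intermediate
12 | 3-bromo-4-(2,3-dibromo-4,5-dimethoxybenzyl)-5-(hydroxymethyl)benzene-1,2-diol | OCc1cc(O)c(O)c(Br)c1Cc1cc(OC)c(OC)c(Br)c1Br | intermediate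
13 | 3,4-dibromo-5-[2-bromo-6-(bromomethyl)-3,4-dihydroxybenzyl]benzene-1,2-diol | BrCc1cc(O)c(O)c(Br)c1Cc1cc(O)c(O)c(Br)c1Br | intermediate
14 | 3,4-dibromo-5-[2-bromo-3,4-dihydroxy-6-(hydroxymethyl)benzyl]benzene-1,2-diol (CNP0203154.0) | OCc1cc(O)c(O)c(Br)c1Cc1cc(O)c(O)c(Br)c1Br | target

**Step count and risks**

Total steps: 9. Longest linear sequence: 9 steps (1 → 14); compounds 4, 6 and 8 enter as bought.

Most likely to fail:

1. Step 5 (cycloaddition). The hindered diborylalkyne may fail to enter the silyl-substituted cobaltacycle, so that the diyne is consumed by self-oligomerisation or is held as a stable CpCo–cyclobutadiene or –cyclohexadiene complex. Fallback: replace the catalytic three-component cocyclisation by a stepwise, stoichiometric assembly on zerovalent cobalt. Alkyne 8 is first bound with Co2(CO)8 (pentane, rt) as the alkyne complex [μ-1,2-bis(4,4,5,5-tetramethyl-1,3,2-dioxaborolan-2-yl)ethyne]Co2(CO)6 F1. This complex is then heated with diyne 7 in refluxing xylenes, so that the reluctant alkyne is already on the metal when the diyne arrives. The product should again be cycloadduct 9, where the route resumes.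

2. Step 6 (bromodesilylation). Ipso-attack at the crowded, electron-poor carbon may be slow, bromine may attack a carbon–boron bond instead, or the silyl bromide that is released may open the cyclic ether. Fallback: reverse the order of the two heteroatom exchanges so that silicon is replaced on an electron-rich ring. Cycloadduct 9 is oxidised (H2O2, NaOH, THF) to racemic 1-(2,3-dibromo-4,5-dimethoxyphenyl)-7-(trimethylsilyl)-1,3-dihydroisobenzofuran-5,6-diol F2. Methylation (MeI, K2CO3, DMF) gives racemic 1-(2,3-dibromo-4,5-dimethoxyphenyl)-5,6-dimethoxy-7-(trimethylsilyl)-1,3-dihydroisobenzofuran F3. Br2 in CH2Cl2 at low temperature should now substitute silicon ortho to a methoxy group, both positions para to the methoxy groups being blocked, to give racemic 7-bromo-1-(2,3-dibromo-4,5-dimethoxyphenyl)-5,6-dimethoxy-1,3-dihydroisobenzofuran F4. Ionic reduction with a limited amount of Et3SiH in CF3CO2H gives [3-bromo-2-(2,3-dibromo-4,5-dimethoxybenzyl)-4,5-dimethoxyphenyl]methanol F5. BBr3 then cleaves all four methyl ethers and joins the route at benzylic bromide 13.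

3. Step 7 (ionic reduction). With boron on ring A and a twisted para-methoxy group on ring B the cyclic ether may not ionise, and forcing the acidity may cause protodeboronation. Fallback: oxidise first and let a para-hydroxyl group drive the ionisation. Bromide 10 is treated with H2O2 and NaOH in THF to give racemic 7-bromo-1-(2,3-dibromo-4,5-dimethoxyphenyl)-1,3-dihydroisobenzofuran-5,6-diol F6. Its hydroxyl para to the ring carbon that carries the acetal carbon should allow ring opening with Et3SiH (1.1 equiv) in CF3CO2H/CH2Cl2 at −20 °C; the silane is limited so that the freed CH2OH is not reduced further. This delivers compound 12, where the route resumes.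

**Further compounds**

F1 | step 5 | [μ-1,2-bis(4,4,5,5-tetramethyl-1,3,2-dioxaborolan-2-yl)ethyne]Co2(CO)6 | CC1(C)OB(OC1(C)C)C23C4(B5OC(C)(C)C(C)(C)O5)[Co]2(=C=O)(=C=O)(=C=O)[Co]34(=C=O)(=C=O)=C=O
F2 | step 6 | racemic 1-(2,3-dibromo-4,5-dimethoxyphenyl)-7-(trimethylsilyl)-1,3-dihydroisobenzofuran-5,6-diol | C[Si](C)(C)c1c(O)c(O)cc2c1C(c1cc(OC)c(OC)c(Br)c1Br)OC2
F3 | step 6 | racemic 1-(2,3-dibromo-4,5-dimethoxyphenyl)-5,6-dimethoxy-7-(trimethylsilyl)-1,3-dihydroisobenzofuran | C[Si](C)(C)c1c(OC)c(OC)cc2c1C(c1cc(OC)c(OC)c(Br)c1Br)OC2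
F4 | step 6 | racemic 7-bromo-1-(2,3-dibromo-4,5-dimethoxyphenyl)-5,6-dimethoxy-1,3-dihydroisobenzofuran | Brc1c(OC)c(OC)cc2c1C(c1cc(OC)c(OC)c(Br)c1Br)OC2
F5 | step 6 | [3-bromo-2-(2,3-dibromo-4,5-dimethoxybenzyl)-4,5-dimethoxyphenyl]methanol | OCc1cc(OC)c(OC)c(Br)c1Cc1cc(OC)c(OC)c(Br)c1Br
F6 | step 7 | racemic 7-bromo-1-(2,3-dibromo-4,5-dimethoxyphenyl)-1,3-dihydroisobenzofuran-5,6-diol | Brc1c(O)c(O)cc2c1C(c1cc(OC)c(OC)c(Br)c1Br)OC2
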